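The numbers in the tables were generated by integration for substances that don't exist.

The late end of this flask was what I lacked: Tuesday's readings stop at 5.00 h and Monday's at 8.00 h, while 12 h is asked. So I built the flask up one step at a time.

common to all: Sub 0.50 M

| flask | Ptn | remark | time | volume of the second phase over the first |
|---|---|---|---|---|
| Tuesday's | 0.75 M | the very flask that is asked about, followed so far |  |  |
| Monday's | 1.5 M | run made earlier |  |  |
| flask | 0.750 M |  | 12 h | 2.0 |

| run | time / h | Tgt / % |
|---|---|---|
| Tuesday's | 0.333 | 1.2 |
| Tuesday's | 1.00 | 0.1 |
| Tuesday's | 1.50 | 0 |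
| Tuesday's | 2.50 | 1.6 |
| Tuesday's | 4.00 | 1.4 |
| Tuesday's | 5.00 | 2.5 |
| Monday's | 0.667 | 0 |
| Monday's | 1.00 | 0 |
| Monday's | 2.00 | 2.4 |
| Monday's | 3.00 | 3.9 |
| Monday's | 5.00 | 2.4 |
| Monday's | 8.00 | 8.7 |

(readings scatter by 1 percentage point)

- in the second phase: Ptn; everything else is in the first
- charges count per volume of the first phase; a concentration in a rate is the amount of a species over the volume of its own phase; every rate counts per litre of the first phase
- what was read earlier has a scatter of 1 percentage point, one standard deviation
- on the list of suspects stand: Ptn2 <-> Ptn; Ptn2 -> Sdp; Sub + Ptn2 -> Tgt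
- the earlier runs hold the two phases in the same ratio of volumes as the flask asked about

- Tgt at 12 h, in percent of the Sub charged
- the change that raises the amount of Tgt at 12 h, in percent of the Sub charged most ("none" if none brings more than 2 percentage points) (epsilon / eta / none)
- amount of Tgt at 12 h, in percent of the Sub charged, after eta

I began with the main step, Sub + Ptn2 -> Tgt. Sub stayed close to its charge, since the highest reading of Tgt was 8.7%, so the step is pseudo-first-order in Ptn2. Tgt should then climb in step with time and with the Ptn charge. I named the fraction of the Ptn charge that turns up as Tgt each hour the capture rate. A least-squares line through the origin, over both runs, gave: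

capture rate = 0.00314 /h

Tgt at 12 h, as a fraction of the Sub charge = capture rate × time × Ptn charge / Sub charge = 5.65%

With Monday's Ptn charge, the same line gives 11.3%.

Next I added the transfer Ptn2 <-> Ptn. Ptn2 must first fill, so there is a lag, but a lag of 1.00 h costs 0.47 percentage points, less than the scatter of 1 point, and I subtracted nothing.

Last came Ptn2 -> Sdp, which takes Ptn away unseen and should bend the capture rate down late. The last readings give 0.00333 /h on Tuesday and 0.00363 /h on Monday, so that crossing from filling to draining could not be read, and I kept my number. On my line eta gains 5.7 points, above the bar of 2 points. No run gave a number for epsilon, but I expected a doubled transfer coefficient to raise Ptn2 by a factor of 2 at best and a doubled Ptn charge to give that factor in full, so I chose eta.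

The forecast gave 5.7% (4% to 7.5%) and eta with 11.5% (9% to 14.5%), on the ground that "Doubling Ptn doubles Ptn2 regardless".

The flask gave 5.92% at 12 h, and 11.5% after eta, a gain of 5.6 points against 2.5 points for epsilon, with these steps behind it:

    Ptn2 ⇌ Ptn, rate k1*([Ptn2] - [Ptn]/K1) per volume of the first phase (partition coefficient = 2.20, kL = 0.00382 /min)
    Ptn2 → Sdp (k = 0.0121 /min)
    Sub + Ptn2 → Tgt (k = 0.00309 /M/min)

At 12.0 h, 61.0% of the Ptn charge was still in the flask. Its capture rate over those hours came to 0.00329 /h. Left until 30 h, the same flask held 11.1% Tgt with 29.6% of its Ptn, and its capture rate had dropped to 0.00247 /h.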